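**Retrosynthetic overview**

1. Numbering: ring carbons C1–C11 as they appear in the SMILES string, Ca = the OCH2 carbon. The target is a nortricyclene (apex C6; bridges C1, C7, C11; cyclopropane C8–C9–C10) fused to ring A (C1–C6). The cyclopropane is tied through C9 to C1 and through C10 to the carbinol carbon C11, and ring A is trans-fused to the ring C1–C6–C7–C8–C9.
2. Key disconnection: C1–C9 and C10–C11, closed in one strain-release radical bicyclisation through a 1-methylcyclopropene (C9=C10) that hangs on C6 via C7. A flat ring-A radical would close cis to the C7 ring and give the C1 epimer, so the radical is made at a bridgehead: C1 is locked by a lactone tether Ca(=O)–O–C4 and activated as the bromide.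
3. The precursor comes from the Diels–Alder adduct of 3-bromo-2-pyrone and 3-methylbut-2-enal, which gives ring A, the gem-dimethyl C5, the formyl group on C6, the lactone tether and the bridgehead bromide in one step. C6 is then alkylated with the enantiopure cyclopropenylmethyl iodide made from propyne and ethyl diazoacetate.
4. After the cascade: hydroboration of C2=C3 (C3–OH), LiAlH4 opening of the lactone (Ca–OH, C4–OH), then orthoester-controlled acetylation (C3 acetate, C4–OH free).
5. Order of ring formation: cyclopropene (step 1), ring A with its lactone bridge (step 4), then the two five-membered cage rings C1–C6–C7–C8–C9 and C6–C7–C8–C10–C11 (step 6).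

Key step: step 6

Remark: the Diels–Alder adduct of step 4 is made and used as the racemate; the enantiopure iodide of step 3 turns its two antipodes into diastereomers in step 5, and only the one with the (1S,4S,5S) bicycle is carried on.

**Step 1**
Reactants: 1 propyne; 2 ethyl diazoacetate
Product: 3 ethyl (1R)-2-methylcycloprop-2-ene-1-carboxylate
Conditions: Rh2(OAc)(DPTI)3 (divalent rhodium; DPTI = 4,5-diphenyl-1-(trifluoromethylsulfonyl)imidazolidin-2-one N-anion, the ligand antipode that gives the (1R) ester), excess 1, slow addition of 2, CH2Cl2, 0 °C
Reagents that add atoms: none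
Why: Rhodium-carbene cyclopropenation of a terminal alkyne, a known catalytic asymmetric reaction in which the chiral catalyst sets C8.

**Step 2**
Reactants: 3 ethyl (1R)-2-methylcycloprop-2-ene-1-carboxylate
Product: 4 [(1R)-2-methylcycloprop-2-en-1-yl]methanol
Conditions: i-Bu2AlH (2.5 equiv), Et2O, −78 to −20 °C; aq. sodium potassium tartrate; kept cold in solution
Reagents that add atoms: none
Why: Hydride reduction of the ester to the primary alcohol, which leaves the cyclopropene and C8 untouched.

**Step 3**
Reactants: 4 [(1R)-2-methylcycloprop-2-en-1-yl]methanol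
Product: 5 (3R)-3-(iodomethyl)-1-methylcycloprop-1-ene
Conditions: I2, PPh3, imidazole, CH2Cl2, −20 to 0 °C; used at once as a cold solution
Reagents that add atoms: iodine, II
Why: Appel-type iodination by SN2 at the primary carbon, so C8 is not involved; low temperature should suppress ionisation of the cyclopropenylmethyl system.

**Step 4**
Reactants: 6 3-bromo-2H-pyran-2-one; 7 3-methylbut-2-enal
Product: 8 rac-(1S,4S)-4-bromo-6,6-dimethyl-3-oxo-2-oxabicyclo[2.2.2]oct-7-ene-5-carbaldehyde (both epimers at the formyl-bearing carbon)
Conditions: 7 (5 equiv), CH2Cl2, 1.1 GPa, 25 °C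
Reagents that add atoms: none
Why: Diels–Alder reaction of the bromopyrone, which should follow the usual regiochemistry of 3-bromo-2-pyrone with acceptor-substituted alkenes and put the formyl-bearing carbon next to the C–Br bridgehead (C6 next to C1) and CMe2 next to the C–O bridgehead (C5 next to C4); the bicycle fixes C1 and C4 relative to each other, and room temperature under pressure should avoid loss of CO2.

**Step 5**
Reactants: 8 rac-(1S,4S)-4-bromo-6,6-dimethyl-3-oxo-2-oxabicyclo[2.2.2]oct-7-ene-5-carbaldehyde; 5 (3R)-3-(iodomethyl)-1-methylcycloprop-1-ene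
Product: 10 (1S,4S,5S)-4-bromo-6,6-dimethyl-5-{[(1R)-2-methylcycloprop-2-en-1-yl]methyl}-3-oxo-2-oxabicyclo[2.2.2]oct-7-ene-5-carbaldehyde, via potassium enolate 9 (not isolated)
Conditions: KN(SiMe3)2 (0.95 equiv), THF, −78 °C; DMPU, 5, −78 to −30 °C; chromatography, which removes the (1R,4R,5R) diastereomer formed from the other antipode of 8
Reagents that add atoms: none
Why: C-alkylation of the aldehyde enolate (SN2), in which bromide cannot leave by β-elimination because that would need a bridgehead double bond, the slight deficit of base leaves the acidic cyclopropene C–H alone, and the iodide is expected to enter on the face flanked by the hydrogen-free lactone bridge and anti to the etheno bridge, which sets C6 with C7 syn to the lactone carbonyl; the enantiopure iodide converts the two antipodes of 8 into separable diastereomers.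

**Step 6**
Reactants: 10 (1S,4S,5S)-4-bromo-6,6-dimethyl-5-{[(1R)-2-methylcycloprop-2-en-1-yl]methyl}-3-oxo-2-oxabicyclo[2.2.2]oct-7-ene-5-carbaldehyde
Product: 12 pentacyclic lactone alcohol (C1–C9 and C10–C11 closed; C11–OH on the C7 side), via titanium alkoxide 11 (not isolated)
Conditions: (C5Me5)TiCl3 (3 equiv), Zn dust (6 equiv), THF, 25 °C (gives trivalent titanium (C5Me5)TiCl2), then dilution with benzene (THF:benzene 1:9); slow addition of 10 in benzene, final 5 mM, 25 °C; aq. NH4Cl
Reagents that add atoms: none
Why: Proposed new method: trivalent titanium abstracts the bridgehead bromine (as it does from tertiary alkyl halides in titanium-mediated Giese additions), giving a σ-radical at C1 that can neither flatten nor invert, so the C1 configuration of 10 is kept and its orbital points anti to C5 and gauche to both C6 substituents. This radical adds 5-exo-trig to the unsubstituted cyclopropene carbon C9 with release of cyclopropene strain (ring C1–C6–C7–C8–C9), and the tertiary cyclopropyl σ-radical at C10 then adds 5-exo-trig to the titanium-bound aldehyde carbon C11 (ring C6–C7–C8–C10–C11), the metal taking up the oxygen-centred radical as the tetravalent titanium alkoxide 11 before the strained cage alkoxy radical can fragment by β-scission. The closest known reaction types are tin-radical debromination at the bridgehead of bromopyrone cycloadducts, carbon-radical additions to cyclopropenes, and radical cyclisations onto aldehydes promoted by trivalent titanium. C9 is set because the tether forces attack on the cyclopropene face syn to C7 (cis-bicyclo[3.1.0]), C10 because only its endo orbital reaches the formyl group on C6, and C11 because the titanium-bearing oxygen turns to the open C7 side, away from C2. The step needs attack at C9 and not at C10, and closure before hydrogen abstraction from THF: the methyl group on C10 together with the C6/C8 relative configuration (which places C10 under C11 only after attack at C9) secures the first, dilution with benzene the second, and the absence of any metal hydride leaves the cyclopropene unreduced. A planar ring-A radical would close cis to the C7 ring and give the C1 epimer, which is why the radical is made at the lactone-locked bridgehead.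

**Step 7**
Reactants: 12 pentacyclic lactone alcohol
Product: 14 hydroxy lactone with the new C3 hydroxyl cis to the C4 lactone oxygen, via bis-borane 13 (not isolated)
Conditions: 9-BBN (2.5 equiv), THF, 25 to 45 °C; then H2O2, aq. NaH2PO4/Na2HPO4 (pH 7), 0 °C to rt
Reagents that add atoms: hydrogen peroxide, OO
Why: Hydroboration–oxidation: 9-BBN should add syn from the lactone-bridge face (the other face is screened by a C5 methyl and by C11) with boron on C3, the carbon remote from the quaternary C1 and the one favoured by the allylic C4–O bond, and oxidation with retention sets C3; the C3–B and C4–O bonds are held near 60° by the bicycle, so neither syn nor anti elimination is open, and a shift of the lactone acyl group to the new hydroxyl would be harmless because step 8 reduces the lactone.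

**Step 8**
Reactants: 14 hydroxy lactone
Product: 15 tetraol (Ca–OH, C3–OH, C4–OH, C11–OH)
Conditions: LiAlH4, THF, 0 °C to reflux; H2O, aq. NaOH work-up
Reagents that add atoms: none
Why: Hydride reduction of the lactone frees the primary alcohol at Ca and the C4 hydroxyl and touches no stereocentre.

**Step 9**
Reactants: 15 tetraol
Product: 17 diacetate orthoester (Ca–OAc, C11–OAc, C3/C4 as cyclic methyl orthoacetate), via cyclic orthoester 16 (not isolated)
Conditions: MeC(OMe)3 (1.2 equiv), PPTS (cat.), CH2Cl2, rt; then Et3N, Ac2O, DMAP, 40 °C
Reagents that add atoms: trimethyl orthoacetate, COC(C)(OC)OC; acetic anhydride, CC(=O)OC(C)=O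
Why: Orthoester exchange should close the five-membered ring on the cis-3,4-diol first, Et3N then stops further acid-catalysed exchange with the Ca hydroxyl, and DMAP-catalysed acylation acetylates the primary Ca–OH and the hindered C11–OH.

**Step 10**
Reactants: 17 diacetate orthoester
Product: 18 CNP0197219.1 (target)
Conditions: AcOH–H2O (4:1), rt
Reagents that add atoms: water, O
Why: Mild acid hydrolysis of a cyclic orthoester goes through the dioxolanylium ion and opens to the axial ester, here the C3 acetate that is syn-axial to the C1 CH2OAc group on the cage-locked chair of ring A, leaving the equatorial C4 hydroxyl free.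

**Compound list**

1 | propyne | CC#C | starting material
2 | ethyl diazoacetate | CCOC(=O)C=[N+]=[N-] | starting material
3 | ethyl (1R)-2-methylcycloprop-2-ene-1-carboxylate | CCOC(=O)[C@@H]1C=C1C | intermediate
4 | [(1R)-2-methylcycloprop-2-en-1-yl]methanol | OC[C@@H]1C=C1C | intermediate
5 | (3R)-3-(iodomethyl)-1-methylcycloprop-1-ene | IC[C@@H]1C=C1C | intermediate
6 | 3-bromo-2H-pyran-2-one | O=C1OC=CC=C1Br | starting material
7 | 3-methylbut-2-enal | CC(C)=CC=O | starting material
8 | rac-(1S,4S)-4-bromo-6,6-dimethyl-3-oxo-2-oxabicyclo[2.2.2]oct-7-ene-5-carbaldehyde, both C5 epimers (racemate, one antipode drawn) | O=C4[C@]1(Br)C=C[C@H](O4)C(C)(C)C1C=O | intermediate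
9 | potassium enolate of 8 (racemate, one antipode drawn) | O=C4[C@]1(Br)C=C[C@H](O4)C(C)(C)C1=C[O-].[K+] | intermediate
10 | (1S,4S,5S)-4-bromo-6,6-dimethyl-5-{[(1R)-2-methylcycloprop-2-en-1-yl]methyl}-3-oxo-2-oxabicyclo[2.2.2]oct-7-ene-5-carbaldehyde (cyclopropenylmethyl group on the lactone-bridge side; key-step precursor) | O=C4[C@]1(Br)C=C[C@H](O4)C(C)(C)[C@]1(C=O)C[C@@H]1C=C1C | intermediate
11 | tetravalent titanium alkoxide of 12, RO–Ti(C5Me5)Cl2 | O=C4[C@]12C=C[C@H](O4)C(C)(C)[C@]13C[C@@H]1[C@H]2[C@]1(C)[C@H]3[O-].[Ti+4].Cc1c(C)c(C)[c-](C)c1C.[Cl-].[Cl-] | intermediate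
12 | pentacyclic lactone alcohol: nortricyclene cage fused to the 2-oxabicyclo[2.2.2]oct-7-en-3-one, C11–OH on the C7 side (key-step product) | O=C4[C@]12C=C[C@H](O4)C(C)(C)[C@]13C[C@@H]1[C@H]2[C@]1(C)[C@H]3O | intermediate
13 | bis-borane: C3–B(9-BBN) syn to the lactone bridge, C11–O–B(9-BBN) | O=C4[C@]12C[C@H](B5C6CCCC5CCC6)[C@H](O4)C(C)(C)[C@]13C[C@@H]1[C@H]2[C@]1(C)[C@H]3OB7C8CCCC7CCC8 | intermediate
14 | hydroxy lactone: C3–OH cis to the C4 lactone oxygen, C11–OH | O=C4[C@]12C[C@H](O)[C@H](O4)C(C)(C)[C@]13C[C@@H]1[C@H]2[C@]1(C)[C@H]3O | intermediate
15 | tetraol (Ca–OH, C3–OH, C4–OH, C11–OH) | OC[C@]12C[C@H](O)[C@H](O)C(C)(C)[C@]13C[C@@H]1[C@H]2[C@]1(C)[C@H]3O | intermediate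
16 | C3/C4 cyclic methyl orthoacetate of 15 (orthoester carbon unassigned) | OC[C@]12C[C@@H]5OC(C)(OC)O[C@@H]5C(C)(C)[C@]13C[C@@H]1[C@H]2[C@]1(C)[C@H]3O | intermediate
17 | Ca,C11-diacetate of 16 | CC(=O)OC[C@]12C[C@@H]5OC(C)(OC)O[C@@H]5C(C)(C)[C@]13C[C@@H]1[C@H]2[C@]1(C)[C@H]3OC(C)=O | intermediate
18 | CNP0197219.1 | CC(=O)OC[C@]12C[C@H](OC(C)=O)[C@H](O)C(C)(C)[C@]13C[C@@H]1[C@H]2[C@]1(C)[C@H]3OC(C)=O | target

**Step count**

Total steps: 10. Longest linear sequence: 9 steps (1, 2, 3, 5, 6, 7, 8, 9, 10); step 4 is a one-step branch.

**Three steps most likely to fail**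

Step 6 (key step). The bromine abstraction may be slow, the C10 cyclopropyl radical may take a hydrogen atom from the medium before it reaches the formyl group, or the cage alkoxy radical may escape the metal and open by β-scission, which would move the formyl group to C10. The fallback uses known reaction types in separate steps, sets out from 10 and comes back at 12. The aldehyde of 10 is reduced with NaBH4 in MeOH at 0 °C to the primary alcohol F1. A bromine atom-transfer radical cyclisation ((Bu3Sn)2 cat., sunlamp, benzene) then forms C1–C9 and leaves bromine on C10, giving the cyclopropyl bromide alcohol F2. Oxidation with catalytic Pr4NRuO4 (heptavalent ruthenium) and N-methylmorpholine N-oxide returns the aldehyde as the cyclopropyl bromide aldehyde F3. An intramolecular Barbier reaction with SmI2 (divalent samarium) and HMPA in THF at −78 °C closes C10–C11 on the metal-bound carbonyl and gives 12.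

Step 5. Substitution at the enolate carbon, which lies between a bridgehead and CMe2, may be slow, so O-alkylation or decay of the cyclopropenylmethyl iodide can take over. Entry of the iodide from the etheno-bridge face would in addition give the C6 epimer, which would have to be removed at the stage of 10. The fallback sets out from 8 and comes back at 10. Condensation of 8 with tert-butylamine (MgSO4, CH2Cl2) gives the N-tert-butyl imine F4 as the racemate. Deprotonation with LiN(i-Pr)2 in THF at −78 °C and alkylation of the carbon-selective aza-enolate with 5 gives the alkylated imine F5 together with the diastereomeric imine F6 from the other antipode of F4. F6 is removed by chromatography on Et3N-washed silica. Hydrolysis of F5 with buffered aqueous oxalic acid gives 10.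

Step 4. The β,β-disubstituted enal may add too slowly, and forcing conditions would lead to loss of CO2 from the adduct. The fallback sets out from 7 and comes back at 8. The more reactive 3,5-dibromo-2H-pyran-2-one (O=C1OC=C(Br)C=C1Br) is used as the diene and gives the dibromo adduct F7. The vinylic bromine is then removed with Bu3SnH and catalytic Pd(PPh3)4 (zerovalent palladium) in THF at room temperature, where oxidative addition should take place at the vinylic and not at the tertiary bridgehead C–Br bond, and this gives 8.

**Further compounds**

F1 | step 6 | primary alcohol from reduction of the formyl group of 10 | O=C4[C@]1(Br)C=C[C@H](O4)C(C)(C)[C@]1(CO)C[C@@H]1C=C1C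
F2 | step 6 | cyclopropyl bromide alcohol (C1–C9 closed, bromine on C10, C10 unassigned) | O=C4[C@]12C=C[C@H](O4)C(C)(C)[C@]1(CO)C[C@@H]1[C@H]2C1(C)Br
F3 | step 6 | cyclopropyl bromide aldehyde (C10 unassigned) | O=C4[C@]12C=C[C@H](O4)C(C)(C)[C@]1(C=O)C[C@@H]1[C@H]2C1(C)Br
F4 | step 5 | N-tert-butyl imine of 8 (racemate, one antipode drawn) | O=C4[C@]1(Br)C=C[C@H](O4)C(C)(C)C1C=NC(C)(C)C
F5 | step 5 | N-tert-butyl imine of 10 | O=C4[C@]1(Br)C=C[C@H](O4)C(C)(C)[C@]1(C=NC(C)(C)C)C[C@@H]1C=C1C
F6 | step 5 | diastereomeric N-tert-butyl imine with the (1R,4R,5R) bicycle, from the other antipode of F4 | O=C4[C@@]1(Br)C=C[C@@H](O4)C(C)(C)[C@@]1(C=NC(C)(C)C)C[C@@H]1C=C1C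
F7 | step 4 | 4,7-dibromo analogue of 8, extra bromine on the vinylic carbon next to the oxygen-bearing bridgehead (racemate, one antipode drawn) | O=C4[C@]1(Br)C=C(Br)[C@H](O4)C(C)(C)C1C=O
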